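(The earlier runs and the new flask were generated by integration on assumed constants; scatter was added.)

The north-west run almost closes its own books, so its ledger comes first, followed by gamma's.

| flask | starting material | partner | protic impurity | temperature | remark | time |
|---|---|---|---|---|---|---|
| east | 17 mM | 12.6 mM | 3.6 mM | 55 °C | run made earlier |  |
| north-west | 26 mM | 12.6 mM | 3.6 mM | 74 °C | run made earlier |  |
| south-east | 12 mM | 25 mM | 3.6 mM | 55 °C | run made earlier |  |
| alpha | 12 mM | 12.6 mM | 3.60 mM | 70 °C |  | 30 h |
| gamma | 12 mM | 12.6 mM | 3.60 mM | 78 °C |  | 30 h |

| run | time / h | starting material / % | intermediate / % | product / % |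
|---|---|---|---|---|
| east | 6.00 | 90.7 | 5.4 | 0.3 |
| east | 12.0 | 82.9 | 10.6 | 0.6 |
| east | 20.0 | 73.8 | 16.5 | 1.2 |
| east | 30.0 | 63.9 | 22.0 | 2.4 |
| east | 40.0 | 55.9 | 26.5 | 4.7 |
| east | 48.0 | 51.2 | 29.6 | 5.9 |
| north-west | 3.00 | 68.3 | 25.7 | 1.5 |
| north-west | 6.00 | 47.4 | 41.8 | 4.8 |
| north-west | 10.0 | 29.6 | 52.6 | 9.3 |
| north-west | 15.0 | 16.5 | 59.6 | 14.8 |
| north-west | 20.0 | 9.6 | 63.2 | 18.6 |
| north-west | 25.0 | 4.8 | 64.2 | 20.4 |
| south-east | 4.00 | 94.3 | 3.9 | 0.7 |
| south-east | 12.0 | 82.0 | 10.5 | 1.0 |
| south-east | 25.0 | 67.6 | 17.4 | 3.4 |
| south-east | 30.0 | 63.5 | 19.8 | 5.1 |
| south-east | 48.0 | 48.7 | 24.1 | 10.8 |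

(standard deviation of a reading: 0.3 percentage points)

* which of these there is most of at the end, counted by the starting material in it, alpha (starting material / intermediate / product)
* which of these there is most of at the end, counted by the starting material in it, gamma (starting material / intermediate / product)
* how much there is at the end of the one of these that leads, in percent of the starting material charged: alpha
* how much there is at the end of the one of these that leads, in percent of the starting material charged: gamma

- product is meant together with its idle adduct
- steps that have been proposed: partner + intermediate -> product; partner + product <-> idle adduct; starting material + protic impurity -> quenched substrate; starting material -> intermediate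

1. At 25.0 h the north-west run holds starting material 4.8%, intermediate 64.2% and product 20.4%. The missing 10.6% is entered as quenched substrate.
2. Product slows in that run. Its gain from 20.0 h to 25.0 h is half its gain from 15.0 h to 20.0 h, yet intermediate rises from 59.6% to 64.2%. This reading fits a second partner going into idle adduct with each product.
3. The partner room is charged partner over twice the charged starting material: 52.5% for alpha and gamma, 24.2% for north-west. The fill is product over room. The north-west run reads 84.2%.
4. Gamma's books are reckoned here as an estimate. Quenched substrate is taken at the north-west share, although that run differs in charge and temperature, and starting material counts as nil. Intermediate and product then share 89.4%, so intermediate leads while product stays below 44.7%, a lead fill of 85.1%.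
5. The north-west run came close to that fill, but with twice gamma's starting material, at 74 °C against 78 °C. On this estimate, which is no bound, intermediate stands first in gamma, narrowly. Alpha at 70 °C is cooler than gamma, and intermediate is judged first there too, without a ledger of its own.

The forecast gives intermediate at 52% for alpha and intermediate at 47% for gamma, on the ground that “each product ties up a second partner”.

The simulation gives intermediate at 52.2% for alpha and intermediate at 48.2% for gamma.

    partner + intermediate → product (k = 2.10 /M/h, Ea = 78.0 kJ/mol)
    partner + product ⇌ idle adduct, settled at all times (K = 3300 /M, ΔH = −4.00 kJ/mol)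
    starting material + protic impurity → quenched substrate (k = 4.70 /M/h, Ea = 57.0 kJ/mol)
    starting material → intermediate (k = 0.0680 /h, Ea = 118 kJ/mol)
    (constants at 70 °C)

Gamma's product, 40.6%, fills 77.3% of the room, below the lead fill of 85.1%. The neighbouring flask is alpha with 32 mM of partner, so its room is 133%, more than the whole charge of starting material. Alpha's books carry starting material 9.31% and quenched substrate 14.1%, which puts the neighbour's lead point at 38.3%, a fill of 28.7%. The neighbour keeps those entries, 9.31% and 14.1%. Its product fills 35.9%, above that point, and product leads with 47.7% against intermediate at 28.9%.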